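## Structural features

The target is a depside: two benzene rings joined only by an aryl ester, in which the carboxyl carbon on C1' of ring B (a 2,3,4-trihydroxy-6-methylbenzoyl unit) acylates the C4 oxygen of ring A (a methyl 2,4-dihydroxy-3,6-dimethylbenzoate unit). There is no stereocentre and no ring fusion, so the problem is one of substitution pattern and of chemoselectivity among five phenolic oxygens and two esters. Ring A carries CO2CH3 at C1, a free hydroxyl at C2, methyl at C3, the acylated oxygen at C4, hydrogen at C5 and methyl at C6. Ring B is also pentasubstituted, and its carbonyl group sits between an oxygen at C2' and a methyl at C6', which makes it a hindered acyl donor. The fragile groups are the aryl ester (cleaved or transesterified by alkoxide, hydroxide or amines), the methyl ester, and the pyrogallol unit of ring B, which is oxidised by air under basic conditions. The real difficulty is to obtain O2 and O4 of ring A in differentiated form, to make a congested ester at O4 only, and to unmask ring B last under neutral conditions. The key step exploits the C2(OH)–C3(CH3)–C4(O) sequence of ring A: a vinylketene supplies C1, C2, C5 and C6, and 1-siloxypropyne supplies C3 and C4, so C2 emerges as a free phenol and C4 as a silyl ether.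

## Logic of the disconnections

21 to 20. The three phenolic O–H bonds of ring B are written as O–benzyl bonds. This postpones the air-sensitive triol to the last step and leaves only the chelated C2 hydroxyl of ring A free during ester formation. The forward step must be neutral and reductive so that neither ester is touched.

20 to 13 and 18. The bond between the ring B carbonyl carbon and O4 of ring A is cut, and O4 is written as its silyl ether. The target falls into two rings of similar size and the route becomes convergent. The forward step must remove silicon from O4 and put a doubly ortho-substituted acyl group on the same oxygen while O2 stays free; O2 is hydrogen-bonded to the ester and flanked on both sides, which should help.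

18 to 17, 16, 15 and 14. The C–Cl bond leads back to the acid and the acid to an aldehyde. The bond from ring carbon C1' to the carbonyl carbon is then cut, and the O–benzyl bonds of 15 lead back to 14. Ring B is bought with its three oxygens and its methyl group in place, and only one carbon is added. The formylation needs no regiocontrol because the two open positions of 15 are equivalent by symmetry; the oxidation must leave the electron-rich ring unchlorinated.

13 to 5 and 9. Three skeletal bonds of ring A are cut: C2–C3, C4–C5 and C1–C2. A pentasubstituted arene with two different oxygens becomes two open-chain compounds, and O2 and O4 are differentiated from the moment the ring exists. The forward step requires that 5 rearranges to a ketene with the ester trans to the ketene carbon, that 9 adds in one orientation only, and that the pericyclic steps outrun ketene dimerisation.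

5 to 3, then to 1 and 2. The carbon–nitrogen bond at C5 is cut (diazo transfer to the acetyl methyl group), then the C2=C3 double bond (olefination). Both starting materials are commodity chemicals and no diazomethane is needed. The forward steps require mono-olefination of a symmetrical dione with (E) selectivity, and diazo transfer to a methyl ketone that is also a Michael acceptor.

9 to 6. The O–Si bond is cut, and the alkyne is traced to an ester by removing the carbon that sits between the methyl group and the oxygen-bearing carbon. The alkyne comes from a bulk ester in one flask. The forward step requires that the rearrangement runs to the ynolate and that silylation occurs on oxygen.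

## Other disconnections considered

Alternative 1: The cut is made at both bonds of the depside carbonyl carbon, C1'–C(=O) of ring B and C(=O)–O4 of ring A, so the carbonyl carbon comes from carbon monoxide.
- Forward step: 1,2,3-tris(benzyloxy)-4-iodo-5-methylbenzene A1, CO and methyl 2,4-dihydroxy-3,6-dimethylbenzoate A2 would be joined with Pd(OAc)2, Xantphos and Et3N. Oxidative addition of A1 to zerovalent palladium, CO insertion and capture of the acylpalladium species by the C4 hydroxyl of A2 would give the tribenzyl depside A3, which is the same compound as 20.
- In favour: two bonds form in one operation and the plan is fully convergent. A1 would be one electrophilic iodination away from 15, whereas the chosen plan needs formylation, oxidation and chloride formation (steps 6 to 8). On step economy for ring B it is the better plan; in the final hydrogenolysis the two are equal.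
- Against: the iodide is flanked by a benzyloxy and a methyl group, and the electron-poor phenol is a weak nucleophile for the acylpalladium intermediate. Hydrodehalogenation and direct C–O coupling can compete. The choice between O4 and O2 of A2 rests on intrinsic reactivity and is not fixed by a silyl ether. Toxic CO gas must be handled.
- Comparison: the alternative does not say where ring A comes from, so A2 must still be made (for instance by desilylating 13). It replaces steps 6 to 9 and not the key step. Mechanistically it trades a predictable acyl substitution for a catalytic cycle with two hindered partners.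

Alternative 2: Ring B is cut at C1–C6 and C3–C4 and taken back to a non-aromatic cyclohexane-1,3-dione.
- Forward step: KOtBu would add tert-butyl 3-oxobutanoate A4 to methyl (E)-but-2-enoate A5 (Michael addition, C1–C6). The acetyl methyl group would then close onto the methyl ester (Dieckmann condensation, C3–C4) to give tert-butyl 6-methyl-2,4-dioxocyclohexane-1-carboxylate A6. Oxidation of C3 to the ketone level (for example by diazo transfer and oxygen-atom transfer) would give trione A7, a tautomer of tert-butyl 2,3,4-trihydroxy-6-methylbenzoate A8, into which it should enolise.
- In favour: bulk starting materials, ground-state polar chemistry without light or a diazo ketone in the ring-forming step, and easy scale-up. In safety and robustness of the key step itself it is the better of the two. In regiochemical certainty it is the equal of the chosen plan.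
- Against: it builds a ring that can be bought in aromatic form as 14. After A8 the three hydroxyls must still be benzylated and the tert-butyl ester removed before acylation, so the ring B arm would be at least two steps longer than steps 5 to 8. Vicinal tricarbonyl compounds such as A7 hydrate readily and can ring-contract under base.
- Comparison: the C2/C4 differentiation of ring A, which is the real selectivity problem, is left unsolved.

Alternative 3: Ring B is cut at C5–C6 and C1–C2 and built onto ring A after the ester bond is in place.
- Forward step: 4-chloro-2,3-diisopropoxycyclobut-2-en-1-one A9 and methyl 2-hydroxy-3,6-dimethyl-4-{[(2E)-3-(tributylstannyl)but-2-enoyl]oxy}benzoate A10 would undergo Stille coupling (Pd2(dba)3, tri(2-furyl)phosphine, warm dioxane) to form C5–C6. The resulting 4-alkenylcyclobutenone would open in the same pot to a dienylketene and close C1–C2 by 6π electrocyclisation to give methyl 2-hydroxy-4-[(2-hydroxy-3,4-diisopropoxy-6-methylbenzoyl)oxy]-3,6-dimethylbenzoate A11.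
- In favour: the pericyclic sequence is the same as in the chosen key step and equally dependable in regiochemistry (equal on mechanism). It is thermal, so it is better in avoiding photochemistry and a diazo compound. The ester bond is made from an unhindered butenoic acid before ring B exists, which is better than acylating with a doubly ortho-substituted benzoyl chloride.
- Against: stoichiometric organotin, and a squarate-derived chloride A9 that itself takes several steps. A10 needs selective O4 acylation of A2, so ring A must again come from elsewhere. The two isopropyl ethers of A11 must be cleaved at the end with a Lewis acid such as BCl3 in the presence of two esters, which is harsher than the hydrogenolysis of step 10.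
- Comparison: the step counts should be close, with the chosen plan ahead because ring B is bought and not built.

Key step: step 4

## Remarks before the route

- Assumption: the Wittig step is expected to favour the (E)-keto ester, as is usual for a stabilised ylide; any (Z)-isomer is removed before diazo transfer.
- The atom mapping of 5, 9 and 13 was checked against the mechanism (Wolff shift; C2–C3 and C4–C5 in the cycloaddition; C2–C5 broken on opening; C1–C2 on closure). No structure needed correction.
- Precursor design: 5 is used as the geometrically pure (E)-isomer, because a (Z)-ketene could close onto its own ester oxygen. 5 is made with a crystalline, shock-insensitive sulfonyl azide, kept cold and dark in solution, and photolysed in a flow cell of small hold-up volume. No diazomethane, CO gas or tin is used.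
- Intermediate 4 passes through an acidic aqueous work-up but is not purified, and is treated as not isolated.

## Route

Step 1
Reactants: 1 butane-2,3-dione; 2 methyl (triphenylphosphoranylidene)acetate
Product: 3 methyl (E)-3-methyl-4-oxopent-2-enoate
Conditions: 1 (3 equiv), CH2Cl2, 0 °C to rt
Reagents that add atoms: none
Why: Wittig olefination with a stabilised ylide; the 1,2-dione is much more electrophilic than the keto ester product and is used in excess, so only one carbonyl should react, and the stabilised ylide favours the (E)-alkene with the ester trans to the acetyl group.

Step 2
Reactants: 3 methyl (E)-3-methyl-4-oxopent-2-enoate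
Product: 5 methyl (E)-5-diazo-3-methyl-4-oxopent-2-enoate, via trifluoroacetyl ketone 4 (not isolated)
Conditions: LiN(SiMe3)2, THF, −78 °C, then CF3CO2CH2CF3; acidic work-up; then 4-acetamidobenzenesulfonyl azide, Et3N, H2O (1 equiv), MeCN, rt
Reagents that add atoms: 2,2,2-trifluoroethyl trifluoroacetate, FC(F)(F)COC(=O)C(F)(F)F (the CF3CO group of 4 only); 4-acetamidobenzenesulfonyl azide, CC(=O)Nc1ccc(cc1)S(=O)(=O)N=[N+]=[N-] (the two diazo nitrogens of 5)
Why: Detrifluoroacetylative diazo transfer: kinetic deprotonation occurs at the acetyl methyl group (the only hydrogen-bearing alpha position of the ketone), Claisen acylation gives the activated 1,3-diketone 4, and the sulfonyl azide transfers N2 to its central carbon while the trifluoroacetyl group leaves on the sulfonamide nitrogen. The conditions are mild enough to spare the enoate and its (E) geometry.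

Step 3
Reactants: 6 ethyl acetate
Product: 9 triisopropyl(prop-1-yn-1-yloxy)silane, via lithium dibromoenolate 7 (not isolated), via lithium ynolate 8 (not isolated)
Conditions: CH2Br2, LiTMP (lithium 2,2,6,6-tetramethylpiperidide), THF, −78 °C; 6; LiN(SiMe3)2, −78 to −20 °C; n-BuLi, −78 °C to rt; TIPSCl, −78 to 0 °C
Reagents that add atoms: dibromomethane, BrCBr (one alkyne carbon; the bromines of 7); lithium bis(trimethylsilyl)amide, [Li+].C[Si](C)(C)[N-][Si](C)(C)C (the lithium of 7 and 8); chlorotriisopropylsilane, CC(C)[Si](Cl)(C(C)C)C(C)C
Why: Kowalski ester homologation stopped at the ynolate: LiCHBr2 adds to the ester carbonyl, the adduct collapses and is enolised to 7, bromine–lithium exchange gives the alpha-bromo alpha-keto dianion, and the methyl group shifts with loss of LiBr to give 8. The bulky chlorosilane should silylate 8 on oxygen and not on carbon.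

Step 4
Reactants: 5 methyl (E)-5-diazo-3-methyl-4-oxopent-2-enoate; 9 triisopropyl(prop-1-yn-1-yloxy)silane
Product: 13 methyl 2-hydroxy-3,6-dimethyl-4-[(triisopropylsilyl)oxy]benzoate, via vinylketene 10 (not isolated), via vinylcyclobutenone 11 (not isolated), via dienylketene 12 (not isolated)
Conditions: 9 (1.5 equiv), hν (medium-pressure Hg lamp, Pyrex filter, flow cell), CH2Cl2, rt; then toluene, 80 °C
Reagents that add atoms: none
Why: Irradiation expels N2 from 5 and the alkenyl group migrates (photochemical Wolff rearrangement) to give (E)-vinylketene 10. The polarised siloxyalkyne 9 adds across the ketene C=C bond in a regioselective (2+2) cycloaddition: its nucleophilic methyl-bearing carbon bonds to the electrophilic ketene carbonyl carbon (C2–C3) and its siloxy-bearing carbon to the ketene alpha carbon (C4–C5), which gives 4-alkenylcyclobutenone 11 and places the methyl group between the two oxygens. Light or gentle heat opens 11 by reversible 4π conrotatory cleavage of the C2–C5 bond to dienylketene 12. Ring A, the only ring formed, then closes by a thermally allowed disrotatory 6π electrocyclisation that joins ketene carbon C2 to the ester-bearing alkene carbon C1, and the cyclohexadienone tautomerises irreversibly to phenol 13; the heating period drives any remaining 11 through this sequence. The closest known reaction type is the second-generation Danheiser benzannulation of alpha-diazo enones with siloxyalkynes, which gives resorcinol monosilyl ethers. No stereocentre is created. The step needs regioselectivity in the cycloaddition, which the oxygen-induced polarisation of 9 secures, and a ketene that closes on carbon, which the (E) geometry secures by holding the ester outside the closing termini and away from the ketene carbon; the new C2 hydroxyl is tied up in a hydrogen bond to the ester and should not compete with 9 for the ketene.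

Step 5
Reactants: 14 5-methylbenzene-1,2,3-triol
Product: 15 1,2,3-tris(benzyloxy)-5-methylbenzene
Conditions: BnBr (3.5 equiv), K2CO3, DMF (degassed, N2), rt to 60 °C
Reagents that add atoms: benzyl bromide, BrCc1ccccc1
Why: Threefold Williamson ether synthesis; exclusion of air keeps the electron-rich triolate from oxidising before it is alkylated.

Step 6
Reactants: 15 1,2,3-tris(benzyloxy)-5-methylbenzene
Product: 16 2,3,4-tris(benzyloxy)-6-methylbenzaldehyde
Conditions: POCl3, DMF, 0 to 70 °C; then aq NaOAc
Reagents that add atoms: N,N-dimethylformamide, CN(C)C=O (the formyl carbon); water, O (the carbonyl oxygen)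
Why: Vilsmeier–Haack formylation; the two open ring positions of 15 are equivalent by symmetry and each is ortho and para to a benzyloxy group, so one regioisomer is expected, and the aldehyde deactivates the ring against a second formylation.

Step 7
Reactants: 16 2,3,4-tris(benzyloxy)-6-methylbenzaldehyde
Product: 17 2,3,4-tris(benzyloxy)-6-methylbenzoic acid
Conditions: NaClO2, NaH2PO4, 2-methylbut-2-ene, t-BuOH/THF/H2O, rt
Reagents that add atoms: sodium chlorite, [Na+].[O-]Cl=O
Why: Pinnick oxidation; the alkene scavenges the hypochlorous acid that would otherwise chlorinate the electron-rich ring, and the benzyl ethers are inert.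

Step 8
Reactants: 17 2,3,4-tris(benzyloxy)-6-methylbenzoic acid
Product: 18 2,3,4-tris(benzyloxy)-6-methylbenzoyl chloride
Conditions: (COCl)2, DMF (cat.), CH2Cl2, 0 °C to rt; volatiles removed, used at once
Reagents that add atoms: oxalyl chloride, O=C(Cl)C(Cl)=O
Why: Acid chloride formation through the Vilsmeier-type chloroiminium catalyst; the low temperature and the volatile by-products keep the ortho benzyl ether intact.

Step 9
Reactants: 13 methyl 2-hydroxy-3,6-dimethyl-4-[(triisopropylsilyl)oxy]benzoate; 18 2,3,4-tris(benzyloxy)-6-methylbenzoyl chloride
Product: 20 methyl 2-hydroxy-3,6-dimethyl-4-{[2,3,4-tris(benzyloxy)-6-methylbenzoyl]oxy}benzoate, via cesium phenoxide 19 (not isolated)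
Conditions: CsF (1.2 equiv), DMF, rt; then 18 (1.2 equiv), 0 °C to rt
Reagents that add atoms: cesium fluoride, [Cs+].[F-] (the cesium counter-ion of 19 only)
Why: Fluoride-induced desilylation followed by O-acylation in one pot: fluoride cleaves the aryl O–Si bond (the phenoxide para to the ester is a good leaving group) and the cesium phenoxide attacks the aroyl chloride by addition–elimination. The C2 hydroxyl stays protonated, hydrogen-bonded to the ester and shielded on both sides, so the oxygen that was silylated is the one that is acylated.

Step 10
Reactants: 20 methyl 2-hydroxy-3,6-dimethyl-4-{[2,3,4-tris(benzyloxy)-6-methylbenzoyl]oxy}benzoate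
Product: 21 methyl 2-hydroxy-3,6-dimethyl-4-[(2,3,4-trihydroxy-6-methylbenzoyl)oxy]benzoate
Conditions: H2 (1 atm), 10% Pd/C, EtOAc, rt
Reagents that add atoms: none
Why: Hydrogenolysis of the three benzyl aryl ethers; the aryl ester and the methyl ester are inert to these neutral conditions, and a non-nucleophilic solvent excludes transesterification of the depside.

## Compound list

1 | butane-2,3-dione | CC(=O)C(C)=O | starting material
2 | methyl (triphenylphosphoranylidene)acetate | COC(=O)C=P(c1ccccc1)(c1ccccc1)c1ccccc1 | starting material
3 | methyl (E)-3-methyl-4-oxopent-2-enoate | COC(=O)/C=C(\C)C(C)=O | intermediate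
4 | methyl (E)-6,6,6-trifluoro-3-methyl-4,6-dioxohex-2-enoate | COC(=O)/C=C(\C)C(=O)CC(=O)C(F)(F)F | intermediate (not isolated)
5 | methyl (E)-5-diazo-3-methyl-4-oxopent-2-enoate | COC(=O)/C=C(\C)C(=O)C=[N+]=[N-] | intermediate
6 | ethyl acetate | CCOC(C)=O | starting material
7 | lithium 1,1-dibromoprop-1-en-2-olate | [Li+].CC([O-])=C(Br)Br | intermediate (not isolated)
8 | lithium prop-1-yn-1-olate | [Li+].CC#C[O-] | intermediate (not isolated)
9 | triisopropyl(prop-1-yn-1-yloxy)silane | CC#CO[Si](C(C)C)(C(C)C)C(C)C | intermediate
10 | methyl (2E)-3-methyl-5-oxopenta-2,4-dienoate | COC(=O)/C=C(\C)C=C=O | intermediate (not isolated)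
11 | methyl (2E)-3-{3-methyl-4-oxo-2-[(triisopropylsilyl)oxy]cyclobut-2-en-1-yl}but-2-enoate (racemic) | COC(=O)/C=C(\C)C1C(=O)C(C)=C1O[Si](C(C)C)(C(C)C)C(C)C | intermediate (not isolated)
12 | methyl (2E,4E)-3,6-dimethyl-7-oxo-5-[(triisopropylsilyl)oxy]hepta-2,4,6-trienoate | COC(=O)/C=C(\C)/C=C(/O[Si](C(C)C)(C(C)C)C(C)C)\C(C)=C=O | intermediate (not isolated)
13 | methyl 2-hydroxy-3,6-dimethyl-4-[(triisopropylsilyl)oxy]benzoate | COC(=O)c1c(C)cc(O[Si](C(C)C)(C(C)C)C(C)C)c(C)c1O | intermediate
14 | 5-methylbenzene-1,2,3-triol | Cc1cc(O)c(O)c(O)c1 | starting material
15 | 1,2,3-tris(benzyloxy)-5-methylbenzene | Cc1cc(OCc2ccccc2)c(OCc2ccccc2)c(OCc2ccccc2)c1 | intermediate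
16 | 2,3,4-tris(benzyloxy)-6-methylbenzaldehyde | Cc1cc(OCc2ccccc2)c(OCc2ccccc2)c(OCc2ccccc2)c1C=O | intermediate
17 | 2,3,4-tris(benzyloxy)-6-methylbenzoic acid | Cc1cc(OCc2ccccc2)c(OCc2ccccc2)c(OCc2ccccc2)c1C(=O)O | intermediate
18 | 2,3,4-tris(benzyloxy)-6-methylbenzoyl chloride | Cc1cc(OCc2ccccc2)c(OCc2ccccc2)c(OCc2ccccc2)c1C(=O)Cl | intermediate
19 | cesium 3-hydroxy-4-(methoxycarbonyl)-2,5-dimethylphenolate | [Cs+].[O-]c1cc(C)c(C(=O)OC)c(O)c1C | intermediate (not isolated)
20 | methyl 2-hydroxy-3,6-dimethyl-4-{[2,3,4-tris(benzyloxy)-6-methylbenzoyl]oxy}benzoate | COC(=O)c1c(C)cc(OC(=O)c2c(C)cc(OCc3ccccc3)c(OCc3ccccc3)c2OCc2ccccc2)c(C)c1O | intermediate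
21 | methyl 2-hydroxy-3,6-dimethyl-4-[(2,3,4-trihydroxy-6-methylbenzoyl)oxy]benzoate | COC(=O)c1c(C)cc(OC(=O)c2c(C)cc(O)c(O)c2O)c(C)c1O | target

## Step count and least certain steps

Total: 10 steps. Longest linear sequence: 6 steps (steps 5, 6, 7, 8, 9 and 10, from 14). The ring A arm (steps 1, 2, 4, 9, 10) has 5 steps.

**Step 4 (key step).**
- Most likely failure: photoisomerisation of the enoate double bond before or after the Wolff rearrangement, after which the ketene can close onto its own ester oxygen and never add 9. The ketene may also dimerise or acylate the product phenol where the local concentration of 9 is low, and the sequence may stall at the cyclobutenone stage if heating is too short.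
- Fallback: take the light out of the annulation. It sets out from 5 and 9 and comes back at 13. Wolff rearrangement of 5 in the dark with catalytic PhCO2Ag and Et3N in aqueous THF (Arndt–Eistert conditions) lets water capture ketene 10 and should give (3E)-5-methoxy-3-methyl-5-oxopent-3-enoic acid F1. Oxalyl chloride with catalytic DMF converts it into methyl (2E)-5-chloro-3-methyl-5-oxopent-2-enoate F2. Slow addition of F2 to Et3N and 9 in toluene regenerates 10 by dehydrochlorination in the ground state, and the same cycloaddition, opening and closure through 11 and 12, finished at 80 °C, should give 13. A shift of the double bond of F1 or F2 into conjugation with the acid terminus is harmless, because both positional isomers lose HCl to the same ketene.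

**Step 2.**
- Most likely failure: conjugate addition of the lithium enolate to unreacted 3, which is a doubly activated Michael acceptor. Deprotonation of the C3 methyl group (vinylogous to the ester) can compete, and the diazo group of 5 may add slowly as a dipole to the enoate of a second molecule on storage.
- Fallback: replace enolate acylation by halogenation and a hydrazine-based diazo synthesis. It sets out from 3 and comes back at 5. Acid-mediated monobromination of the acetyl methyl group with pyrrolidone hydrotribromide in THF gives methyl (2E)-5-bromo-3-methyl-4-oxopent-2-enoate F3. N,N'-Ditosylhydrazine with DBU in THF at 0 °C should then convert the bromomethyl ketone into 5 by N-alkylation and loss of two sulfinate ions, with no lithium enolate, sulfonyl azide or diazomethane.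

**Step 3.**
- Most likely failure: proton transfer from ethyl acetate to the carbenoid or amide base in place of carbonyl addition, leading to self-condensation. Bromine–lithium exchange and rearrangement may be incomplete, silylation may go to carbon, and the small siloxyalkyne may hydrolyse during work-up.
- Fallback: make the ynolate by oxidation of an acetylide. This replaces starting material 6: the sequence sets out from commercial prop-1-yn-1-yllithium F4 and not from a numbered compound, and it comes back to the route at ynolate 8. Lithium tert-butyl peroxide (from anhydrous tert-butyl hydroperoxide and LiN(SiMe3)2 in THF at −78 °C) transfers oxygen to the acetylide carbon of F4 to give 8, which is silylated with TIPSCl as in step 3 to give 9.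

**Step 9.**
- Most likely failure: incomplete cleavage of the Si–O bond next to the C3 methyl group. Attack of the phenoxide on an aroyl chloride with two ortho substituents may be slow, with loss of the chloride to adventitious water, and some acylation at O2 is possible if excess base is present.
- Fallback: separate the two events and activate the acid as an acylium equivalent. It sets out from 13 and 17 and comes back at 20. Desilylation of 13 with Bu4NF buffered with acetic acid in THF gives methyl 2,4-dihydroxy-3,6-dimethylbenzoate F5 (the same compound as A2), which is isolated. Acid 17 is then treated with trifluoroacetic anhydride in toluene; the mixed anhydride reacts through an acylium-like species that is little affected by the two ortho substituents and should acylate the more nucleophilic, non-chelated C4 hydroxyl of F5 to give 20.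

## Further compounds

F1 | step 4 | (3E)-5-methoxy-3-methyl-5-oxopent-3-enoic acid | COC(=O)/C=C(\C)CC(=O)O
F2 | step 4 | methyl (2E)-5-chloro-3-methyl-5-oxopent-2-enoate | COC(=O)/C=C(\C)CC(=O)Cl
F3 | step 2 | methyl (2E)-5-bromo-3-methyl-4-oxopent-2-enoate | COC(=O)/C=C(\C)C(=O)CBr
F4 | step 3 | prop-1-yn-1-yllithium | [Li]C#CC
F5 | step 9 | methyl 2,4-dihydroxy-3,6-dimethylbenzoate | COC(=O)c1c(C)cc(O)c(C)c1O
A1 | alternative 1 | 1,2,3-tris(benzyloxy)-4-iodo-5-methylbenzene | Cc1cc(OCc2ccccc2)c(OCc2ccccc2)c(OCc2ccccc2)c1I
A2 | alternative 1 | methyl 2,4-dihydroxy-3,6-dimethylbenzoate | COC(=O)c1c(C)cc(O)c(C)c1O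
A3 | alternative 1 | methyl 2-hydroxy-3,6-dimethyl-4-{[2,3,4-tris(benzyloxy)-6-methylbenzoyl]oxy}benzoate | COC(=O)c1c(C)cc(OC(=O)c2c(C)cc(OCc3ccccc3)c(OCc3ccccc3)c2OCc2ccccc2)c(C)c1O
A4 | alternative 2 | tert-butyl 3-oxobutanoate | CC(=O)CC(=O)OC(C)(C)C
A5 | alternative 2 | methyl (E)-but-2-enoate | C/C=C/C(=O)OC
A6 | alternative 2 | tert-butyl 6-methyl-2,4-dioxocyclohexane-1-carboxylate (mixture of stereoisomers and enol forms) | CC1CC(=O)CC(=O)C1C(=O)OC(C)(C)C
A7 | alternative 2 | tert-butyl 6-methyl-2,3,4-trioxocyclohexane-1-carboxylate (mixture of stereoisomers and enol forms) | CC1CC(=O)C(=O)C(=O)C1C(=O)OC(C)(C)C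
A8 | alternative 2 | tert-butyl 2,3,4-trihydroxy-6-methylbenzoate | Cc1cc(O)c(O)c(O)c1C(=O)OC(C)(C)C
A9 | alternative 3 | 4-chloro-2,3-diisopropoxycyclobut-2-en-1-one (racemic) | CC(C)OC1=C(OC(C)C)C(Cl)C1=O
A10 | alternative 3 | methyl 2-hydroxy-3,6-dimethyl-4-{[(2E)-3-(tributylstannyl)but-2-enoyl]oxy}benzoate | COC(=O)c1c(C)cc(OC(=O)/C=C(\C)[Sn](CCCC)(CCCC)CCCC)c(C)c1O
A11 | alternative 3 | methyl 2-hydroxy-4-[(2-hydroxy-3,4-diisopropoxy-6-methylbenzoyl)oxy]-3,6-dimethylbenzoate | COC(=O)c1c(C)cc(OC(=O)c2c(C)cc(OC(C)C)c(OC(C)C)c2O)c(C)c1O
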